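**Assumption:** labdane numbering is used (decalin C1–C10, linker C11–C12, succinimide C13–C16); the target SMILES corresponds to (2S,5S,9S,10R,12S,13R), i.e. 10β‑Me, 5α‑H, 9α‑H, 2α‑Cl, with a syn C12/C13 aldol relationship.

## Retrosynthetic overview

1. Succinimide and C12/C13: Evans syn‑aldol of the C12 aldehyde with a 3‑cyanopropanoyl imide, then nitrile hydration and imide closure.
2. C2–Cl from the C2 ketone (axial alcohol, then inversion); C5–H by SmI2 excision of the former phenol oxygen next to the C6 ketone.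
3. Ring B (C9–C10 bond, C8 exocyclic methylene, C9 and C10 stereocentres) by an enantioselective, desymmetrizing intramolecular Hosomi–Sakurai addition onto a Cs‑symmetric 3,5‑dimethyl‑p‑quinol dienone; the other enone arm then takes a methyl to give the C4 gem‑dimethyl.
4. The dienone comes from 2,6‑xylenol (oxidative dearomatization to the quinone monoketal, which is ring A) plus a lithiated dithiane carrying a (Z)‑allylsilane (from 1,3‑dithiane, propargyl bromide, TMSCH2MgCl and ethylene oxide).
5. Ring order: ring A is the dearomatized arene, ring B forms in the key step, the succinimide ring forms last.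

## Route

**Step 1**
Reactants: 1, 2,6‑dimethylphenol
Product: 2, 4,4‑dimethoxy‑2,6‑dimethylcyclohexa‑2,5‑dien‑1‑one
Conditions: PhI(OAc)2 (2.1 equiv), MeOH, 0 °C → rt
Reagents that add atoms: methanol, CO (both OMe groups)
Why: Double oxidative dearomatization of a para‑unsubstituted phenol (via the 4‑methoxyphenol) gives the p‑quinone monoketal, because both ortho positions are blocked by methyl.

**Step 2**
Reactants: 3, 1,3‑dithiane; 4, propargyl bromide
Product: 5, 2‑(prop‑2‑yn‑1‑yl)‑1,3‑dithiane
Conditions: n‑BuLi, THF, −30 °C; then 4, −78 °C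
Reagents that add atoms: none beyond reactants 3 and 4
Why: Corey–Seebach alkylation of 2‑lithio‑1,3‑dithiane (SN2 at the propargylic bromide at low temperature outruns proton transfer from the alkyne).

**Step 3**
Reactants: 5; 6, (trimethylsilyl)methylmagnesium chloride; 7, ethylene oxide
Product: 8, tert‑butyldimethyl{[(3Z)‑5‑(1,3‑dithian‑2‑yl)‑4‑[(trimethylsilyl)methyl]pent‑3‑en‑1‑yl]oxy}silane
Conditions: 6, CuBr·SMe2, Et2O/Me2S, −45 °C; 5, −25 °C; 1‑pentynyllithium, HMPA, then 7, −78 → −20 °C; then TBSCl, imidazole, rt (one pot)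
Reagents that add atoms: TBSCl, CC(C)(C)[Si](C)(C)Cl
Why: Normant syn‑carbocupration of the terminal alkyne puts CH2SiMe3 on the internal carbon and Cu on the terminal carbon cis to it, and epoxide opening by the derived mixed cuprate proceeds with retention, so the CH2CH2O chain ends cis to CH2SiMe3 (Z).

**Step 4**
Reactants: 8; 2
Product: 9, 4‑{2‑[(2Z)‑5‑(tert‑butyldimethylsilyloxy)‑2‑[(trimethylsilyl)methyl]pent‑2‑en‑1‑yl]‑1,3‑dithian‑2‑yl}‑3,5‑dimethyl‑4‑(trimethylsilyloxy)cyclohexa‑2,5‑dien‑1‑one (Cs‑symmetric; C5 carries OTMS and the chain, both β‑carbons carry Me)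
Conditions: n‑BuLi, THF, −30 °C; 2, −78 °C; TMSCl, −78 → 0 °C; then SiO2, aq. oxalic acid, CH2Cl2, rt
Reagents that add atoms: TMSCl, C[Si](C)(C)Cl
Why: Corey–Seebach acyl‑anion 1,2‑addition to the ketal‑protected quinone carbonyl (the in‑plane methyls do not block perpendicular attack), TMSCl traps the alkoxide before it can revert, and the bis‑allylic ketal hydrolyses under mild acid to unveil the symmetric dienone.

**Step 5 (key step)**
Reactants: 9
Product: 10, (5S,9S,10R)‑cis‑fused enone: 9β‑[2‑(TBSO)ethyl]‑4,10β‑dimethyl‑8‑methylidene‑5β‑(trimethylsilyloxy)‑6,6‑(propane‑1,3‑diyldithio)‑octahydronaphthalen‑2‑one with a 3,4‑double bond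
Conditions: enantiopure IDPi (confined imidodiphosphorimidate, 5 mol %), PhMe, −60 °C; then aq. citric acid, THF, 0 °C
Reagents that add atoms: none
Why: Proposed new method: a chiral‑counteranion silylium‑catalysed, desymmetrizing intramolecular Hosomi–Sakurai conjugate addition. The catalyst is silylated in situ and O‑silylates the dienone to a symmetric siloxy‑pentadienyl cation paired with the chiral anion, which selects one enantiotopic β‑carbon for 6‑ring closure by the allylsilane carbon C9 (the antipode giving the 9S,10R series is fixed by an initial screen). The chain can only reach C10 from its own face, so 5‑O and 10‑Me end up cis; a chair transition state with the (Z)‑allylsilane places C11 equatorial and therefore cis to 10‑Me; loss of Me3Si+ gives the exocyclic C8 methylene and turns the catalyst over. The closest known reactions are racemic Lewis‑acid intramolecular Sakurai additions to β‑methyl enones and IDPi/silylium‑catalysed Sakurai and Mukaiyama–Michael reactions.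

**Step 6**
Reactants: 10
Product: 11, (5S,9S,10R)‑4,4,10‑trimethyl analogue of 10 with a saturated ring‑A 2‑ketone
Conditions: Me2CuLi (5 equiv), TMSCl, THF, −78 → −20 °C; then aq. NH4Cl/citric acid
Reagents that add atoms: lithium dimethylcuprate (from MeLi and CuI), [Li+].C[Cu-]C
Why: TMSCl‑accelerated Gilman conjugate addition to the remaining β‑methyl enone builds the C4 gem‑dimethyl (no new stereocentre); the dithiane keeps C6 masked and non‑enolizable.

**Step 7**
Reactants: 11
Product: 12, (5S,9S,10R)‑9‑[2‑(TBSO)ethyl]‑4,4,10‑trimethyl‑8‑methylidene‑5β‑(trimethylsilyloxy)‑cis‑decalin‑2,6‑dione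
Conditions: PhI(OCOCF3)2, NaHCO3, MeCN/H2O (9:1), 0 °C
Reagents that add atoms: water, O
Why: Oxidative dithioacetal hydrolysis under buffered conditions releases the C6 ketone without touching the 1,1‑disubstituted alkene, the silyl ethers or the C2 ketone.

**Step 8**
Reactants: 12
Product: 13, (5S,9S,10R)‑9‑[2‑(TBSO)ethyl]‑4,4,10‑trimethyl‑8‑methylidene‑trans‑decalin‑2,6‑dione
Conditions: SmI2 (2.5 equiv), THF/MeOH, −78 °C
Reagents that add atoms: none
Why: SmI2 reductive cleavage of the α‑siloxy ketone removes the former phenol oxygen, and the Sm(III) enolate is protonated at C5 axially from the α face, anti to the 10β‑methyl, giving the trans‑decalin (5α‑H), which is also the thermodynamic epimer.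

**Step 9**
Reactants: 13
Product: 14, (2R,5S,9S,10R)‑2β‑hydroxy‑9‑[2‑(TBSO)ethyl]‑4,4,10‑trimethyl‑8‑methylidene‑trans‑decalin‑6‑one
Conditions: L‑Selectride (1.05 equiv), THF, −78 °C; aq. NH4Cl
Reagents that add atoms: none
Why: Hydride reduction is selective for the unbranched C2 ketone over the C6 ketone (shielded by C5 and the C4 methyls), and the two syn‑axial methyls (4β, 10β) block the β face, so hydride enters from the α face to give the axial 2β‑alcohol.

**Step 10**
Reactants: 14
Product: 15, (2S,5S,9S,10R)‑2α‑chloro‑9‑[2‑(TBSO)ethyl]‑4,4,10‑trimethyl‑8‑methylidene‑trans‑decalin‑6‑one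
Conditions: PPh3, CCl4, MeCN, 60 °C
Reagents that add atoms: carbon tetrachloride, ClC(Cl)(Cl)Cl
Why: Appel chlorination; chloride displaces the strained axial oxyphosphonium by SN2 from the open α face, inverting C2 to the equatorial 2α‑chloride.

**Step 11**
Reactants: 15
Product: 16, (2S,5S,9S,10R)‑2α‑chloro‑9‑(2‑hydroxyethyl)‑4,4,10‑trimethyl‑8‑methylidene‑trans‑decalin‑6‑one
Conditions: HF·pyridine, THF/pyridine, 0 °C → rt
Reagents that add atoms: none
Why: Mildly acidic desilylation avoids the base‑induced shift of the β,γ‑alkene into conjugation that fluoride/TBAF could cause.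

**Step 12**
Reactants: 16
Product: 17, 2‑[(2S,5S,9S,10R)‑2‑chloro‑4,4,10‑trimethyl‑8‑methylidene‑6‑oxo‑trans‑decalin‑9‑yl]acetaldehyde
Conditions: Dess–Martin periodinane, NaHCO3, CH2Cl2, 0 °C → rt
Reagents that add atoms: none
Why: Neutral Dess–Martin oxidation gives the C12 aldehyde without epimerizing C5 or isomerizing the alkene; the aldehyde is used crude.

**Step 13**
Reactants: 18, 3‑cyanopropanoic acid; 19, (R)‑4‑benzyl‑1,3‑oxazolidin‑2‑one
Product: 20, (R)‑4‑benzyl‑3‑(3‑cyanopropanoyl)‑1,3‑oxazolidin‑2‑one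
Conditions: PivCl, Et3N, THF, −20 °C; then 19, LiCl, rt
Reagents that add atoms: none beyond reactants 18 and 19
Why: Mixed‑anhydride N‑acylation of the Evans auxiliary.

**Step 14**
Reactants: 17; 20
Product: 21, (R)‑4‑benzyl‑3‑{(2R,3S)‑2‑(cyanomethyl)‑3‑hydroxy‑4‑[(2S,5S,9S,10R)‑2‑chloro‑4,4,10‑trimethyl‑8‑methylidene‑6‑oxo‑trans‑decalin‑9‑yl]butanoyl}‑1,3‑oxazolidin‑2‑one
Conditions: 20, Bu2BOTf, i‑Pr2NEt, CH2Cl2, −78 → 0 °C; then 17, −78 → 0 °C; pH 7 buffer, MeOH, H2O2, 0 °C
Reagents that add atoms: none beyond reactants 17 and 20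
Why: Evans syn‑aldol via the Z‑boron enolate and a Zimmerman–Traxler transition state; the (R)‑benzyl auxiliary sets 12S and 13R, and the preformed enolate reacts with the aldehyde only, leaving the hindered C6 ketone alone.

**Step 15**
Reactants: 21
Product: 22, Haterumaimide G
Conditions: [PtH(PMe2OH)(PMe2O)2H] (5 mol %), EtOH/H2O (4:1), 70 °C
Reagents that add atoms: water, O
Why: Neutral Pt‑catalysed nitrile hydration (Ghaffar–Parkins) gives the primary amide, which closes 5‑exo onto the N‑acyl oxazolidinone carbonyl to form the succinimide and release the auxiliary; no base is used, so C13 and the β,γ‑enone are preserved (a trace of Et3N at rt completes the closure if needed).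

## Compound list

1 | 2,6‑dimethylphenol | Cc1cccc(C)c1O | starting material
2 | 4,4‑dimethoxy‑2,6‑dimethylcyclohexa‑2,5‑dien‑1‑one | COC1(OC)C=C(C)C(=O)C(C)=C1 | intermediate
3 | 1,3‑dithiane | C1CSCSC1 | starting material
4 | propargyl bromide | C#CCBr | starting material
5 | 2‑(prop‑2‑yn‑1‑yl)‑1,3‑dithiane | C#CCC1SCCCS1 | intermediate
6 | (trimethylsilyl)methylmagnesium chloride | C[Si](C)(C)C[Mg]Cl | starting material
7 | ethylene oxide | C1CO1 | starting material
8 | (Z)‑allylsilane dithiane TBS ether | CC(C)(C)[Si](C)(C)OCC/C=C(\C[Si](C)(C)C)CC1SCCCS1 | intermediate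
9 | Cs‑symmetric quinol silyl ether dienone | C[Si](C)(C)OC1(C(C)=CC(=O)C=C1C)C1(C/C(C[Si](C)(C)C)=C/CCO[Si](C)(C)C(C)(C)C)SCCCS1 | intermediate
10 | (5S,9S,10R) cis‑fused enone, Sakurai product | C=C1CC2(SCCCS2)[C@]3(O[Si](C)(C)C)C(C)=CC(=O)C[C@]3(C)[C@H]1CCO[Si](C)(C)C(C)(C)C | intermediate
11 | (5S,9S,10R) 4,4,10‑trimethyl ketone, dithiane retained | C=C1CC2(SCCCS2)[C@]3(O[Si](C)(C)C)C(C)(C)CC(=O)C[C@]3(C)[C@H]1CCO[Si](C)(C)C(C)(C)C | intermediate
12 | (5S,9S,10R) 5β‑siloxy cis‑decalin‑2,6‑dione | C=C1CC(=O)[C@]2(O[Si](C)(C)C)C(C)(C)CC(=O)C[C@]2(C)[C@H]1CCO[Si](C)(C)C(C)(C)C | intermediate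
13 | (5S,9S,10R) trans‑decalin‑2,6‑dione | C=C1CC(=O)[C@H]2C(C)(C)CC(=O)C[C@]2(C)[C@H]1CCO[Si](C)(C)C(C)(C)C | intermediate
14 | (2R,5S,9S,10R) 2β‑alcohol | C=C1CC(=O)[C@H]2C(C)(C)C[C@@H](O)C[C@]2(C)[C@H]1CCO[Si](C)(C)C(C)(C)C | intermediate
15 | (2S,5S,9S,10R) 2α‑chloride, TBS ether | C=C1CC(=O)[C@H]2C(C)(C)C[C@H](Cl)C[C@]2(C)[C@H]1CCO[Si](C)(C)C(C)(C)C | intermediate
16 | (2S,5S,9S,10R) chloro keto alcohol | C=C1CC(=O)[C@H]2C(C)(C)C[C@H](Cl)C[C@]2(C)[C@H]1CCO | intermediate
17 | (2S,5S,9S,10R) chloro keto aldehyde | C=C1CC(=O)[C@H]2C(C)(C)C[C@H](Cl)C[C@]2(C)[C@H]1CC=O | intermediate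
18 | 3‑cyanopropanoic acid | N#CCCC(=O)O | starting material
19 | (R)‑4‑benzyl‑1,3‑oxazolidin‑2‑one | O=C1OC[C@@H](Cc2ccccc2)N1 | starting material
20 | (R)‑4‑benzyl‑3‑(3‑cyanopropanoyl)‑1,3‑oxazolidin‑2‑one | N#CCCC(=O)N1[C@H](Cc2ccccc2)COC1=O | intermediate
21 | Evans syn‑aldol adduct (12S,13R) | C=C1CC(=O)[C@H]2C(C)(C)C[C@H](Cl)C[C@]2(C)[C@H]1C[C@H](O)[C@@H](CC#N)C(=O)N1[C@H](Cc2ccccc2)COC1=O | intermediate
22 | Haterumaimide G | C=C1CC(=O)[C@H]2C(C)(C)C[C@H](Cl)C[C@]2(C)[C@H]1C[C@H](O)[C@H]1CC(=O)NC1=O | target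

## Step count and risks

Total steps: 15. Longest linear sequence: 13 (steps 2–12, 14, 15, from 1,3‑dithiane and propargyl bromide).

Steps most likely to fail:

1. **Step 5, enantioselective desymmetrizing Sakurai closure.** The enantioselectivity is unprecedented, the dithiane may bind the silylium catalyst, and a 1,2‑shift of the dithianyl group could compete.
   Fallback: break the symmetry one step earlier by Cu/phosphoramidite‑catalysed enantioselective conjugate methylation of dienone 9 (this makes the C4 gem‑dimethyl and a stereogenic C5), then close ring B with an achiral Lewis acid (EtAlCl2). The cis delivery from C5 and the chair transition state then relay the chirality to C10 and C9.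

2. **Step 6, methyl cuprate addition at C4.** This makes a quaternary carbon next to the fully substituted C5, and electron‑transfer loss of the γ‑siloxy group is possible.
   Fallback: intramolecular methyl delivery from the C5 oxygen. Exchange the 5‑O‑TMS for a (bromomethyl)dimethylsilyl ether, run a 5‑exo radical cyclization onto C4 (Bu3SnH, AIBN), then protodesilylate the oxasilacycle (KOt‑Bu/DMSO or TBAF/DMF) to reveal the methyl.

3. **Step 10, SN2 chlorination of the hindered axial 2β‑alcohol.** E2 elimination to the Δ1/Δ2 olefins can dominate.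
   Fallback: radical deoxychlorination. Convert the C2 alcohol (either epimer) to an oxalate or xanthate, generate the C2 radical photochemically and trap it with a chlorine‑atom donor. The radical is chlorinated from the unhindered α face, giving the equatorial 2α‑chloride without any SN2/E2 competition.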